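**Plan**

- Ring labels: unit 1 is benzo ring A, pyranone ring C and para-phenylene ring B; unit 2 is benzo ring D, pyranone ring E and hydroxyphenyl ring F; ring B is bound through oxygen to C8 of ring D.
- Cuts, in retrosynthetic order: the three O–CH3 bonds; the two C7–O bonds (back to C7–F); the two C8a–O1 bonds of rings C and E together; the two C2 formyl carbons; the ring A C(=O)–CH2 bond (acid chloride plus benzylic zinc); the ring D C(=O)–CH2 bond (Weinreb amide plus benzylic Grignard); the ring D C4a–C4 bond (ortho-lithiation); the ring B–O bond (Ullmann).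
- Enabling feature: in ring A and in ring D, C8a (bearing O1) is ortho and C7 (bearing the hydroxyl) is para to C4a, the carbon that carries the C4 carbonyl. Each of these four C–O bonds can therefore be made by displacing a ketone-activated fluoride. C8–Cl and the C8–O–ring B ether sit meta and come in with the fluoroarenes.
- Forward order: diaryl ether (rings B and D), ring D acylated and joined to ring F, ring A joined through the ring B benzylic carbon, both methylenes formylated, rings C and E closed in one operation, C7 fluorides exchanged for oxygen, ethers cleaved.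
- Stereochemistry: the target has no stereocentre and no configured double bond; the enaminone and enol geometries on the way are transient and vanish when the pyranones form.

Key step: step 10

Assumption: LiN(i-Pr)2 and 4-methoxybenzylmagnesium chloride are used as purchased THF solutions, and 16 is drawn as its chelated (Z,Z)-enol although its tautomers interconvert under the basic conditions of step 10.

**Route**

Step 1
Reactants: 1 4-iodobenzyl alcohol
Product: 2 tert-butyl[(4-iodophenyl)methoxy]dimethylsilane
Conditions: TBSCl, imidazole, DMF, 25 °C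
Reagents that add atoms: tert-butyldimethylsilyl chloride, CC(C)(C)[Si](C)(C)Cl
Why: Silyl ether protection of a primary benzylic alcohol (imidazole-catalysed silylation) is routine and masks the ring B carbinol against the base, the organolithium and the Grignard reagent of steps 2 to 4.

Step 2
Reactants: 2 tert-butyl[(4-iodophenyl)methoxy]dimethylsilane; 3 2,6-difluorophenol
Product: 4 tert-butyl{[4-(2,6-difluorophenoxy)phenyl]methoxy}dimethylsilane
Conditions: CuI (10 mol %), picolinic acid (20 mol %), K3PO4, DMSO, 90 °C
Reagents that add atoms: none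
Why: Ullmann-type diaryl ether coupling: CuI/picolinic acid is suited to ortho,ortho-disubstituted phenols and aryl iodides, the unactivated C–F bonds of 3 are inert to phenoxide, and K3PO4 should leave the alkyl silyl ether untouched.

Step 3
Reactants: 4 tert-butyl{[4-(2,6-difluorophenoxy)phenyl]methoxy}dimethylsilane
Product: 6 3-[4-({[tert-butyl(dimethyl)silyl]oxy}methyl)phenoxy]-2,4-difluoro-N-methoxy-N-methylbenzamide, via ring D aryllithium 5 (not isolated)
Conditions: LiN(i-Pr)2, THF, −78 °C; then cannulated into ClC(O)N(OMe)Me, THF, −78 °C to 0 °C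
Reagents that add atoms: N-methoxy-N-methylcarbamoyl chloride, CON(C)C(Cl)=O
Why: Fluorine-directed ortho-lithiation removes the ring D hydrogen next to fluorine (the two such positions are equivalent by symmetry and nothing on ring B or the CH2OSi group is acidic enough to compete at −78 °C), and inverse addition of the aryllithium to the carbamoyl chloride should give the Weinreb amide without a second addition.

Step 4
Reactants: 6 3-[4-({[tert-butyl(dimethyl)silyl]oxy}methyl)phenoxy]-2,4-difluoro-N-methoxy-N-methylbenzamide; 7 4-methoxybenzylmagnesium chloride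
Product: 9 1-[2,4-difluoro-3-[4-(hydroxymethyl)phenoxy]phenyl]-2-(4-methoxyphenyl)ethanone, via silyl ether ketone 8 (not isolated)
Conditions: THF, 0 °C; then 2 M aq. HCl, 25 °C
Reagents that add atoms: none
Why: Weinreb ketone synthesis: the benzylic Grignard reagent adds only once because the magnesium-chelated tetrahedral adduct persists until the acid quench, which releases the benzyl ketone and, on continued stirring, hydrolyses the primary silyl ether.

Step 5
Reactants: 9 1-[2,4-difluoro-3-[4-(hydroxymethyl)phenoxy]phenyl]-2-(4-methoxyphenyl)ethanone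
Product: 10 1-[3-[4-(chloromethyl)phenoxy]-2,4-difluorophenyl]-2-(4-methoxyphenyl)ethanone
Conditions: SOCl2, cat. DMF, CH2Cl2, 0 °C to 25 °C
Reagents that add atoms: thionyl chloride, O=S(Cl)Cl
Why: Chlorination of a primary benzylic alcohol through its chlorosulfite (deoxychlorination) is standard, and the aryl ketone, aryl fluorides and ethers should be inert under these non-basic conditions.

Step 6
Reactants: 11 3-chloro-2,4-difluorobenzoic acid
Product: 12 3-chloro-2,4-difluorobenzoyl chloride
Conditions: (COCl)2, cat. DMF, CH2Cl2, 25 °C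
Reagents that add atoms: oxalyl chloride, O=C(Cl)C(Cl)=O
Why: Acid chloride formation through the Vilsmeier-type chloroiminium catalyst is standard and leaves the halogenated ring unchanged.

Step 7
Reactants: 10 1-[3-[4-(chloromethyl)phenoxy]-2,4-difluorophenyl]-2-(4-methoxyphenyl)ethanone; 12 3-chloro-2,4-difluorobenzoyl chloride
Product: 14 1-(3-chloro-2,4-difluorophenyl)-2-[4-[2,6-difluoro-3-[(4-methoxyphenyl)acetyl]phenoxy]phenyl]ethanone, via benzylic zinc chloride 13 (not isolated)
Conditions: Zn dust, LiCl, THF, 25 °C; then 12, Pd(PPh3)4 (3 mol %), THF, 0 °C to 25 °C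
Reagents that add atoms: none
Why: LiCl-promoted insertion of zinc into a benzylic C–Cl bond tolerates ketones, and the benzylic zinc chloride should be acylated by 12 in a Negishi acylation, the acyl C–Cl bond adding to zerovalent palladium far faster than any aryl C–Cl or C–F bond.

Step 8
Reactants: 14 1-(3-chloro-2,4-difluorophenyl)-2-[4-[2,6-difluoro-3-[(4-methoxyphenyl)acetyl]phenoxy]phenyl]ethanone
Product: 15 (2E)-1-(3-chloro-2,4-difluorophenyl)-3-(dimethylamino)-2-[4-[3-[(2E)-3-(dimethylamino)-2-(4-methoxyphenyl)prop-2-enoyl]-2,6-difluorophenoxy]phenyl]prop-2-en-1-one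
Conditions: Me2NCH(OMe)2 (excess), toluene, 90 °C
Reagents that add atoms: N,N-dimethylformamide dimethyl acetal, COC(OC)N(C)C
Why: Condensation of both activated deoxybenzoin methylenes with the amide acetal (enaminone formation) runs under neutral conditions, so none of the four aryl fluorides meets a free alkoxide or enolate, and the enaminone nitrogen cannot cyclise.

Step 9
Reactants: 15 the bis-enaminone
Product: 16 (2Z)-1-(3-chloro-2,4-difluorophenyl)-2-[4-[2,6-difluoro-3-[(2Z)-3-hydroxy-2-(4-methoxyphenyl)prop-2-enoyl]phenoxy]phenyl]-3-hydroxyprop-2-en-1-one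
Conditions: 2 M aq. HCl, THF, 25 °C
Reagents that add atoms: water, O
Why: Acid hydrolysis of a vinylogous amide (α-protonation, addition of water to the iminium ion, loss of dimethylamine) should leave each α-formyl ketone as its hydrogen-bonded (Z)-enol, and without base no fluoride displacement can begin.

Step 10
Reactants: 16 the bis(hydroxymethylene) diketone
Product: 17 8-chloro-7-fluoro-3-[4-[[7-fluoro-3-(4-methoxyphenyl)-4-oxochromen-8-yl]oxy]phenyl]chromen-4-one
Conditions: K2CO3 (4 equiv), dry DMF (0.02 M), 25 °C to 60 °C
Reagents that add atoms: none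
Why: K2CO3 deprotonates both enols to 1,3-dicarbonyl-type anions; the formyl-derived oxygen of each adds to the C–F carbon ortho to its own ketone, the anionic σ-adduct is delocalised into that ketone and held further by the neighbouring chlorine or aryloxy group and the second fluorine, and loss of fluoride forms C8a–O1 (intramolecular SNAr, addition–elimination). The closest known reaction type is the base-mediated cyclisation of ortho-fluoroaryl β-dicarbonyl enolates to chromones and its nitrogen counterpart in quinolone synthesis, here run twice in one molecule. Ring C and ring E each close by a six-membered exo attack of oxygen on an aromatic sp2 carbon (6-exo-trig addition, then elimination). No stereocentre is formed. The step needs ortho over para fluorine selectivity and O- over C-attack: only the ortho carbon lies within reach of the tethered oxygen, C-attack would require a four-membered ring, and the para fluorines could be attacked only by a second molecule, which high dilution disfavours. The C8 chlorine and the C8 aryloxy group are meta to the ketone and poorer leaving groups, so they should stay, and the two surviving fluorines become C7–F, para to each new C4 carbonyl.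

Step 11
Reactants: 17 the bis(7-fluorochromone)
Product: 18 8-chloro-7-methoxy-3-[4-[[7-methoxy-3-(4-methoxyphenyl)-4-oxochromen-8-yl]oxy]phenyl]chromen-4-one
Conditions: NaOMe (4 equiv), MeOH–THF, 60 °C; then AcOH
Reagents that add atoms: sodium methoxide, C[O-].[Na+]
Why: Each C7–F is para to the C4 carbonyl of its chromone, so methoxide should displace both by SNAr while C8–Cl (meta to the carbonyl, poorer leaving group) stays, and any reversible methoxide addition at C2 should be undone on acidification.

Step 12
Reactants: 18 the trimethyl ether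
Product: 19 bisoflavolin J (8-chloro-7-hydroxy-3-[4-[[7-hydroxy-3-(4-hydroxyphenyl)-4-oxochromen-8-yl]oxy]phenyl]chromen-4-one)
Conditions: BBr3 (10 equiv), CH2Cl2, −78 °C to 25 °C; then ice-water
Reagents that add atoms: none
Why: BBr3 demethylation of aryl methyl ethers (bromide attack on the methyl group of each boron-complexed ether) should free the three phenols on aqueous work-up without cleaving the diaryl ether, the aryl chloride or the pyranones.

**Compound list**

1 | 4-iodobenzyl alcohol | OCc1ccc(I)cc1 | starting material
2 | tert-butyl[(4-iodophenyl)methoxy]dimethylsilane | CC(C)(C)[Si](C)(C)OCc1ccc(I)cc1 | intermediate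
3 | 2,6-difluorophenol | Oc1c(F)cccc1F | starting material
4 | tert-butyl{[4-(2,6-difluorophenoxy)phenyl]methoxy}dimethylsilane | CC(C)(C)[Si](C)(C)OCc1ccc(Oc2c(F)cccc2F)cc1 | intermediate
5 | [3-[4-({[tert-butyl(dimethyl)silyl]oxy}methyl)phenoxy]-2,4-difluorophenyl]lithium (not isolated) | [Li]c1ccc(F)c(Oc2ccc(CO[Si](C)(C)C(C)(C)C)cc2)c1F | intermediate
6 | 3-[4-({[tert-butyl(dimethyl)silyl]oxy}methyl)phenoxy]-2,4-difluoro-N-methoxy-N-methylbenzamide | CON(C)C(=O)c1ccc(F)c(Oc2ccc(CO[Si](C)(C)C(C)(C)C)cc2)c1F | intermediate
7 | 4-methoxybenzylmagnesium chloride | COc1ccc(C[Mg]Cl)cc1 | starting material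
8 | 1-[3-[4-({[tert-butyl(dimethyl)silyl]oxy}methyl)phenoxy]-2,4-difluorophenyl]-2-(4-methoxyphenyl)ethanone (not isolated) | COc1ccc(CC(=O)c2ccc(F)c(Oc3ccc(CO[Si](C)(C)C(C)(C)C)cc3)c2F)cc1 | intermediate
9 | 1-[2,4-difluoro-3-[4-(hydroxymethyl)phenoxy]phenyl]-2-(4-methoxyphenyl)ethanone | COc1ccc(CC(=O)c2ccc(F)c(Oc3ccc(CO)cc3)c2F)cc1 | intermediate
10 | 1-[3-[4-(chloromethyl)phenoxy]-2,4-difluorophenyl]-2-(4-methoxyphenyl)ethanone | COc1ccc(CC(=O)c2ccc(F)c(Oc3ccc(CCl)cc3)c2F)cc1 | intermediate
11 | 3-chloro-2,4-difluorobenzoic acid | OC(=O)c1ccc(F)c(Cl)c1F | starting material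
12 | 3-chloro-2,4-difluorobenzoyl chloride | O=C(Cl)c1ccc(F)c(Cl)c1F | intermediate
13 | [4-[2,6-difluoro-3-[(4-methoxyphenyl)acetyl]phenoxy]benzyl]zinc chloride (not isolated) | COc1ccc(CC(=O)c2ccc(F)c(Oc3ccc(C[Zn]Cl)cc3)c2F)cc1 | intermediate
14 | 1-(3-chloro-2,4-difluorophenyl)-2-[4-[2,6-difluoro-3-[(4-methoxyphenyl)acetyl]phenoxy]phenyl]ethanone | COc1ccc(CC(=O)c2ccc(F)c(Oc3ccc(CC(=O)c4ccc(F)c(Cl)c4F)cc3)c2F)cc1 | intermediate
15 | (2E)-1-(3-chloro-2,4-difluorophenyl)-3-(dimethylamino)-2-[4-[3-[(2E)-3-(dimethylamino)-2-(4-methoxyphenyl)prop-2-enoyl]-2,6-difluorophenoxy]phenyl]prop-2-en-1-one | O=C(c1ccc(F)c(Cl)c1F)/C(c1ccc(Oc2c(F)ccc(C(=O)/C(=C/N(C)C)c3ccc(OC)cc3)c2F)cc1)=C/N(C)C | intermediate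
16 | (2Z)-1-(3-chloro-2,4-difluorophenyl)-2-[4-[2,6-difluoro-3-[(2Z)-3-hydroxy-2-(4-methoxyphenyl)prop-2-enoyl]phenoxy]phenyl]-3-hydroxyprop-2-en-1-one | O=C(c1ccc(F)c(Cl)c1F)/C(c1ccc(Oc2c(F)ccc(C(=O)/C(=C\O)c3ccc(OC)cc3)c2F)cc1)=C\O | intermediate
17 | 8-chloro-7-fluoro-3-[4-[[7-fluoro-3-(4-methoxyphenyl)-4-oxochromen-8-yl]oxy]phenyl]chromen-4-one | O=c1c(-c2ccc(Oc3c(F)ccc4c(=O)c(-c5ccc(OC)cc5)coc34)cc2)coc2c(Cl)c(F)ccc12 | intermediate
18 | 8-chloro-7-methoxy-3-[4-[[7-methoxy-3-(4-methoxyphenyl)-4-oxochromen-8-yl]oxy]phenyl]chromen-4-one | O=c1c(-c2ccc(Oc3c(OC)ccc4c(=O)c(-c5ccc(OC)cc5)coc34)cc2)coc2c(Cl)c(OC)ccc12 | intermediate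
19 | bisoflavolin J, 8-chloro-7-hydroxy-3-[4-[[7-hydroxy-3-(4-hydroxyphenyl)-4-oxochromen-8-yl]oxy]phenyl]chromen-4-one | O=c1c(-c2ccc(Oc3c(O)ccc4c(=O)c(-c5ccc(O)cc5)coc34)cc2)coc2c(Cl)c(O)ccc12 | target

**Step count and risks**

Total step count: 12. Longest linear sequence: 11 steps (steps 1 to 5 and 7 to 12; step 6 prepares the acid chloride for the convergent step 7).

Steps most likely to fail:

Step 10. The second ring closure may lag behind the first, and in that interval the remaining enolate could attack a para fluorine of another molecule (oligomerisation) or lose its formyl carbon by retro-Claisen cleavage with carbonate and adventitious water. The fallback sets out from 16. Both enols are silylated (Me3SiCl, Et3N, CH2Cl2, 0 °C) to (2Z)-1-(3-chloro-2,4-difluorophenyl)-2-[4-[2,6-difluoro-3-[(2Z)-2-(4-methoxyphenyl)-3-(trimethylsilyloxy)prop-2-enoyl]phenoxy]phenyl]-3-(trimethylsilyloxy)prop-2-en-1-one F1. Catalytic CsF in dry MeCN at 60 °C then frees the enolates a few at a time, each fluoride expelled in a ring closure desilylating the next enol ether. No stoichiometric base or water is present and the free enolate concentration stays low. This fluoride-relayed desilylative SNAr comes back to the route at 17.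

Step 11. Methoxide may add at C2 of the electron-poor pyranones faster than it displaces fluoride, opening rings C and E and, after loss of the formyl carbon, returning deoxybenzoins. The fallback sets out from 17 and uses a hydroxide surrogate instead of an alkoxide. Acetohydroxamic acid and K2CO3 in DMSO at 80 °C (SNAr by the hydroxamate oxygen, then Lossen-type fragmentation of the O-aryl hydroxamate) should give the C7 phenols directly as 8-chloro-7-hydroxy-3-[4-[[7-hydroxy-3-(4-methoxyphenyl)-4-oxochromen-8-yl]oxy]phenyl]chromen-4-one F2. The phenoxides formed make the pyranones less prone to further nucleophilic attack. BBr3 cleavage of the single remaining methyl ether comes back to the route at 19.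

Step 7. The benzylic zinc reagent may be protonated by the acidic methylene of the ketone already in the molecule, or may undergo Wurtz-type homocoupling during the zinc insertion. The fallback sets out from 10 and 12 and joins them by nickel-catalysed reductive cross-electrophile coupling (NiCl2(dme), 4,4'-di-tert-butyl-2,2'-bipyridine, Mn powder, DMA, 25 °C). The benzylic chloride is engaged as a transient radical at nickel and no stoichiometric organometallic is present. It makes no new compound (none F0) and comes back to the route at 14.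

Further compounds
F1 | step 10 | (2Z)-1-(3-chloro-2,4-difluorophenyl)-2-[4-[2,6-difluoro-3-[(2Z)-2-(4-methoxyphenyl)-3-(trimethylsilyloxy)prop-2-enoyl]phenoxy]phenyl]-3-(trimethylsilyloxy)prop-2-en-1-one | O=C(c1ccc(F)c(Cl)c1F)/C(c1ccc(Oc2c(F)ccc(C(=O)/C(=C\O[Si](C)(C)C)c3ccc(OC)cc3)c2F)cc1)=C\O[Si](C)(C)C
F2 | step 11 | 8-chloro-7-hydroxy-3-[4-[[7-hydroxy-3-(4-methoxyphenyl)-4-oxochromen-8-yl]oxy]phenyl]chromen-4-one | O=c1c(-c2ccc(Oc3c(O)ccc4c(=O)c(-c5ccc(OC)cc5)coc34)cc2)coc2c(Cl)c(O)ccc12
F0 | step 7 | none | none
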